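**Retrosynthetic overview**
- The 14-membered ring is closed last at the C5–C6 diene bond by a Pd-catalysed alkenyl–alkenyl coupling: an (E)-alkenylalane, made in the same pot from a terminal alkyne by Zr-catalysed methylalumination, couples with an (E)-alkenyl iodide; acetylation of C1–OH follows.
- C10 carbinol: chelation-controlled MeMgBr addition to a 2-acyloxolane. C8–C9: alkylation of a methyl ketone enolate with an allylic iodide carrying the C6=C7(i-Pr) alkenyl iodide (from propargyl alcohol by Cu-catalysed anti-carbomagnesiation).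
- Oxolane (C11–O–C14) and C1 carbinol: Shi epoxidation of an (E)-trisubstituted alkene, then 5-exo opening by the C11 hydroxyl. That alkene (C1–C2 bond): Negishi sp2–sp3 coupling of an (E)-alkenyl iodide with a homopropargylzinc reagent from but-3-yn-1-ol.
- C11 comes from (S)-epichlorohydrin (propargyl Grignard opening, then sulfonium-ylide homologation to a vinyl carbinol; the vinyl group is a masked acetyl, unmasked by Wacker oxidation).
- Ring order: oxolane first (step 8), 14-membered carbocycle last (step 17).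

Assumption: the SMILES is taken as drawn, i.e. (1S,10R,11S,14R), 4E,6E, with locants C1 = CH–OAc, C2, C3, C4(Me)=C5–C6=C7(i-Pr), C8, C9, C10(Me)(OH), C11 and C14(Me) = oxolane carbons (2,5-cis), C12 and C13 = oxolane CH2; these locants are used throughout.

**Route**

Step 1
Reactants: 1 (S)-epichlorohydrin [(2S)-2-(chloromethyl)oxirane]; 2 propargyl bromide (3-bromoprop-1-yne)
Product: 4 (2S)-1-chlorohex-5-yn-2-ol, via allenylmagnesium bromide 3 (not isolated)
Conditions: 2, Mg, HgCl2 (1 mol %), Et2O, 0 °C; then 1, −78 → −20 °C; aq. NH4Cl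
Reagents that add atoms: none
Why: Grignard opening of the epoxide at its unsubstituted carbon (SN2; the allenyl reagent reacts through its far carbon and so delivers the propargyl group) does not touch the C–O stereocentre, which becomes C11 (S).

Step 2
Reactants: 4 (2S)-1-chlorohex-5-yn-2-ol
Product: 6 (3S)-hept-1-en-6-yn-3-ol, via alkynyl epoxide 5 (not isolated)
Conditions: Me3SI (4 equiv), n-BuLi (3.9 equiv), THF, −20 → 23 °C
Reagents that add atoms: trimethylsulfonium iodide, C[S+](C)C.[I-]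
Why: Dimethylsulfonium methylide first closes the chlorohydrin to the terminal epoxide, then opens it at CH2, and the β-oxido sulfonium salt loses Me2S by ylide-mediated elimination (one-carbon epoxide-to-allylic-alcohol homologation), which adds C9 and leaves the carbinol centre unchanged.

Step 3
Reactants: 6 (3S)-hept-1-en-6-yn-3-ol
Product: 8 (3S,6E)-7-iodo-6-methylhepta-1,6-dien-3-ol, via alkenylalane 7 (not isolated)
Conditions: AlMe3 (3.5 equiv), Cp2ZrCl2 (0.25 equiv), CH2Cl2, 0 → 23 °C; then I2, THF, −30 → 0 °C; aq. KNaC4H4O6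
Reagents that add atoms: trimethylaluminium, C[Al](C)C; iodine, II
Why: Negishi zirconium-catalysed carboalumination adds methyl and aluminium syn across the terminal alkyne with methyl on the inner carbon, and iodinolysis of the C–Al bond with retention gives the E alkenyl iodide (C14=C1); the hydroxyl travels as its aluminium alkoxide and the monosubstituted alkene does not react.

Step 4
Reactants: 9 but-3-yn-1-ol
Product: 11 4-(trimethylsilyl)but-3-yn-1-ol, via bis-silyl ether 10 (not isolated)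
Conditions: n-BuLi (2.1 equiv), THF, −78 °C; Me3SiCl (2.2 equiv), −78 → 23 °C; then 1 M HCl
Reagents that add atoms: chlorotrimethylsilane, C[Si](C)(C)Cl
Why: Double deprotonation and silylation at oxygen and at the alkyne carbon, then selective acid hydrolysis of the labile O–Si bond, leaves the C-silylated (protected) alkyne.

Step 5
Reactants: 11 4-(trimethylsilyl)but-3-yn-1-ol
Product: 12 (4-iodobut-1-yn-1-yl)trimethylsilane
Conditions: I2, PPh3, imidazole, CH2Cl2, 0 → 23 °C
Reagents that add atoms: iodine, II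
Why: Appel-type iodination of the primary alcohol through the alkoxyphosphonium salt (SN2).

Step 6
Reactants: 12 (4-iodobut-1-yn-1-yl)trimethylsilane
Product: 13 [4-(trimethylsilyl)but-3-yn-1-yl]zinc iodide (titrated THF solution)
Conditions: Zn powder (activated with BrCH2CH2Br and Me3SiCl), LiCl, THF, 40 °C
Reagents that add atoms: zinc, [Zn]
Why: LiCl-assisted direct insertion of zinc into the primary C–I bond gives a storable homopropargylzinc reagent that tolerates the silylalkyne.

Step 7
Reactants: 8 (3S,6E)-7-iodo-6-methylhepta-1,6-dien-3-ol; 13 [4-(trimethylsilyl)but-3-yn-1-yl]zinc iodide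
Product: 14 (3S,6E)-6-methyl-11-(trimethylsilyl)undeca-1,6-dien-10-yn-3-ol
Conditions: PdCl2(dppf) (5 mol %), 13 (2.5 equiv), THF, 23 → 45 °C
Reagents that add atoms: none
Why: Negishi sp2–sp3 cross-coupling (oxidative addition of the alkenyl iodide to zerovalent palladium, transmetalation from zinc, reductive elimination) forms C1–C2 with retention of the E geometry; the wide-bite-angle ligand outpaces β-hydride elimination and the excess reagent covers the free hydroxyl.

Step 8
Reactants: 14 (3S,6E)-6-methyl-11-(trimethylsilyl)undeca-1,6-dien-10-yn-3-ol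
Product: 16 (1S)-1-[(2R,5S)-5-ethenyl-2-methyloxolan-2-yl]-5-(trimethylsilyl)pent-4-yn-1-ol, via epoxy alcohol 15 (not isolated)
Conditions: 1,2:4,5-di-O-isopropylidene-β-L-erythro-2,3-hexodiulo-2,6-pyranose (ent-Shi ketone, 0.3 equiv), KHSO5 (as 2KHSO5·KHSO4·K2SO4), K2CO3, Bu4NHSO4, Na2B4O7 buffer (pH 10.5), MeCN/CH2(OMe)2/H2O, 0 °C; then (±)-camphor-10-sulfonic acid (10 mol %), CH2Cl2, 0 °C
Reagents that add atoms: potassium peroxymonosulfate, [K+].[O-]S(=O)(=O)OO
Why: Shi epoxidation (chiral dioxirane, spiro transition state) oxidises only the electron-rich E-trisubstituted alkene and the L-fructose-derived ketone gives the (2S,3S)-oxirane; acid then lets the C11 hydroxyl open it 5-exo at the tertiary carbon with inversion, which sets C14 (R), leaves C1 (S) as the free carbinol and closes the 2,5-cis oxolane.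

Step 9
Reactants: 16 (1S)-1-[(2R,5S)-5-ethenyl-2-methyloxolan-2-yl]-5-(trimethylsilyl)pent-4-yn-1-ol
Product: 17 tert-butyl({(1S)-1-[(2R,5S)-5-ethenyl-2-methyloxolan-2-yl]-5-(trimethylsilyl)pent-4-yn-1-yl}oxy)dimethylsilane
Conditions: t-BuMe2SiOTf (1.5 equiv), 2,6-lutidine (3 equiv), CH2Cl2, −78 → 0 °C
Reagents that add atoms: tert-butyldimethylsilyl trifluoromethanesulfonate, CC(C)(C)[Si](C)(C)OS(=O)(=O)C(F)(F)F
Why: O-Silylation of the hindered secondary C1 hydroxyl with the silyl triflate keeps it from forming a bridged hemiketal with the ketone made next and from interfering with the enolate and Grignard chemistry of steps 14 and 15.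

Step 10
Reactants: 17 C1-silyl ether of the vinyl oxolane
Product: 18 1-{(2S,5R)-5-[(1S)-1-{[tert-butyl(dimethyl)silyl]oxy}-5-(trimethylsilyl)pent-4-yn-1-yl]-5-methyloxolan-2-yl}ethan-1-one
Conditions: PdCl2(quinox) (5 mol %; quinox = 2-(4,5-dihydro-1,3-oxazol-2-yl)quinoline), AgSbF6 (12 mol %), aq. t-BuOOH (12 equiv), CH2Cl2, 0 → 23 °C
Reagents that add atoms: tert-butyl hydroperoxide, CC(C)(C)OO
Why: Catalyst-controlled Tsuji–Wacker oxidation: the cationic Pd–quinox complex delivers the peroxide to the inner carbon of the terminal alkene even next to the ether oxygen, and a 1,2-hydride shift gives the methyl ketone (C10=O, C9 = CH3) without epimerising C11.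

Step 11
Reactants: 19 prop-2-yn-1-ol (propargyl alcohol)
Product: 21 (2Z)-3-iodo-2-(propan-2-yl)prop-2-en-1-ol, via alkenylmagnesium chelate 20 (not isolated)
Conditions: i-PrMgCl (3 equiv), CuI (10 mol %), Et2O, 0 → 35 °C; then I2, −40 → 0 °C; aq. NH4Cl
Reagents that add atoms: isopropylmagnesium chloride, CC(C)[Mg]Cl; iodine, II
Why: Copper-catalysed anti-carbomagnesiation of the propargylic alkoxide (Duboudin reaction) puts isopropyl on C7 and magnesium on C6 cis to the CH2O group in a five-membered chelate, and iodinolysis with retention gives iodine cis to CH2OH, which is the C6=C7 geometry of the target.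

Step 12
Reactants: 21 (2Z)-3-iodo-2-(propan-2-yl)prop-2-en-1-ol
Product: 22 (1Z)-2-(bromomethyl)-1-iodo-3-methylbut-1-ene
Conditions: CBr4 (1.2 equiv), PPh3 (1.25 equiv), CH2Cl2, 0 °C
Reagents that add atoms: carbon tetrabromide, BrC(Br)(Br)Br
Why: Appel bromination of the primary allylic alcohol (SN2 at CH2, no allylic shift at 0 °C) gives the storable bromide with the alkene geometry intact.

Step 13
Reactants: 22 (1Z)-2-(bromomethyl)-1-iodo-3-methylbut-1-ene
Product: 23 (1Z)-1-iodo-2-(iodomethyl)-3-methylbut-1-ene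
Conditions: NaI (2 equiv), acetone, 23 °C, dark; used at once
Reagents that add atoms: sodium iodide, [Na+].[I-]
Why: Finkelstein exchange gives the allylic iodide, which alkylates a lithium enolate at −78 °C where proton transfer between enolate and product (dialkylation, epimerisation at C11) is slow; it is made fresh because it does not keep.

Step 14
Reactants: 18 methyl ketone (2-acetyl oxolane, C1–OSi-t-BuMe2); 23 (1Z)-1-iodo-2-(iodomethyl)-3-methylbut-1-ene
Product: 25 (4E)-1-{(2S,5R)-5-[(1S)-1-{[tert-butyl(dimethyl)silyl]oxy}-5-(trimethylsilyl)pent-4-yn-1-yl]-5-methyloxolan-2-yl}-4-(iodomethylidene)-5-methylhexan-1-one, via lithium enolate 24 (not isolated)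
Conditions: LiN(i-Pr)2 (1.05 equiv), THF, −78 °C; then 23 (1.3 equiv), −78 → −50 °C
Reagents that add atoms: none
Why: Kinetic deprotonation at the methyl group and SN2 alkylation of the lithium enolate at the allylic CH2–I form C8–C9; the alkenyl iodide, silyl ether and silylalkyne do not react with the amide base at −78 °C.

Step 15
Reactants: 25 alkylated ketone (C10=O)
Product: 26 (2R,5E)-2-{(2S,5R)-5-[(1S)-1-{[tert-butyl(dimethyl)silyl]oxy}-5-(trimethylsilyl)pent-4-yn-1-yl]-5-methyloxolan-2-yl}-5-(iodomethylidene)-6-methylheptan-2-ol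
Conditions: MeMgBr (3 equiv), Et2O, −78 °C; aq. NH4Cl
Reagents that add atoms: methylmagnesium bromide, C[Mg]Br
Why: Cram-chelate Grignard addition: magnesium bridges the ketone oxygen and the oxolane oxygen, and methyl attacks the carbonyl face on the side of C11–H (away from ring C12), which sets C10 as R; the alkenyl iodide does not exchange at −78 °C.

Step 16
Reactants: 26 tertiary alcohol (C1–OSi-t-BuMe2, C5–SiMe3)
Product: 27 (1S)-1-{(2R,5S)-5-[(2R,5E)-2-hydroxy-5-(iodomethylidene)-6-methylheptan-2-yl]-2-methyloxolan-2-yl}pent-4-yn-1-ol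
Conditions: Bu4NF (4 equiv), THF, 23 → 45 °C
Reagents that add atoms: none
Why: Fluoride-induced desilylation cleaves both the C1–O–Si and the alkynyl C–Si bonds in one operation and leaves the alkenyl iodide and the tertiary alcohol untouched.

Step 17
Reactants: 27 seco diol (terminal alkyne at C4≡C5, alkenyl iodide at C6)
Product: 29 (1R,2S,5E,7E,11R,12S)-1,5,11-trimethyl-8-(propan-2-yl)-15-oxabicyclo[10.2.1]pentadeca-5,7-diene-2,11-diol, via alkenylalane 28 (not isolated)
Conditions: AlMe3 (5 equiv), Cp2ZrCl2 (1 equiv), ClCH2CH2Cl, 0 → 23 °C; excess AlMe3 removed in vacuo; THF; added by syringe pump over 10 h to Pd2(dba)3 (10 mol %), P(2-furyl)3 (40 mol %), ZnCl2 (1 equiv), THF, 45 °C (final 2 mM); aq. KNaC4H4O6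
Reagents that add atoms: trimethylaluminium, C[Al](C)C
Why: Proposed new method: a one-pot zirconium-catalysed methylalumination of the terminal alkyne followed by intramolecular Pd/Zn-cocatalysed alkenyl–alkenyl coupling of the resulting (E)-alkenylalane with the remote alkenyl iodide, which closes the 14-membered ring at C5–C6 with both diene geometries fixed beforehand (syn Me/Al addition sets C4=C5 as E, the iodide carries C6=C7) while the two hydroxyls travel as aluminium alkoxides; each elementary step (syn-carbometalation, Al-to-Zn-to-Pd transmetalation, oxidative addition of zerovalent palladium into C–I, stereoretentive reductive elimination) is known and alkenyl transfer from aluminium outruns methyl transfer, but the tandem sequence has not been used to close a ring, the closest known reactions being the intermolecular one-pot Negishi carboalumination/cross-coupling to dienes and Stille or Suzuki macrocyclisations of alkenyl iodides.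

Step 18
Reactants: 29 macrocyclic diol
Product: 30 (1R,2S,5E,7E,11R,12S)-11-hydroxy-1,5,11-trimethyl-8-(propan-2-yl)-15-oxabicyclo[10.2.1]pentadeca-5,7-dien-2-yl acetate
Conditions: Ac2O (3 equiv), pyridine, 4-(dimethylamino)pyridine (0.1 equiv), CH2Cl2, 23 °C
Reagents that add atoms: acetic anhydride, CC(=O)OC(C)=O
Why: Nucleophile-catalysed acylation esterifies only the secondary C1 hydroxyl, because the tertiary C10 hydroxyl is too hindered to react at 23 °C.

**Compound list**
1 | (2S)-2-(chloromethyl)oxirane [(S)-epichlorohydrin] | ClC[C@@H]1CO1 | starting material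
2 | 3-bromoprop-1-yne (propargyl bromide) | BrCC#C | starting material
3 | allenylmagnesium bromide (propa-1,2-dien-1-ylmagnesium bromide) | C=C=C[Mg]Br | intermediate
4 | (2S)-1-chlorohex-5-yn-2-ol | ClC[C@@H](O)CCC#C | intermediate
5 | (2S)-2-(but-3-yn-1-yl)oxirane | C1[C@@H](O1)CCC#C | intermediate
6 | (3S)-hept-1-en-6-yn-3-ol | C=C[C@@H](O)CCC#C | intermediate
7 | dimethyl{(1E,5S)-5-[(dimethylalumanyl)oxy]-2-methylhepta-1,6-dien-1-yl}alumane | C=C[C@@H](O[Al](C)C)CC/C(C)=C/[Al](C)C | intermediate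
8 | (3S,6E)-7-iodo-6-methylhepta-1,6-dien-3-ol | C=C[C@@H](O)CC/C(C)=C/I | intermediate
9 | but-3-yn-1-ol | OCCC#C | starting material
10 | trimethyl{[4-(trimethylsilyl)but-3-yn-1-yl]oxy}silane | C[Si](C)(C)OCCC#C[Si](C)(C)C | intermediate
11 | 4-(trimethylsilyl)but-3-yn-1-ol | OCCC#C[Si](C)(C)C | intermediate
12 | (4-iodobut-1-yn-1-yl)trimethylsilane | ICCC#C[Si](C)(C)C | intermediate
13 | [4-(trimethylsilyl)but-3-yn-1-yl]zinc iodide (LiCl-solvated, in THF) | I[Zn]CCC#C[Si](C)(C)C | intermediate
14 | (3S,6E)-6-methyl-11-(trimethylsilyl)undeca-1,6-dien-10-yn-3-ol | C=C[C@@H](O)CC/C(C)=C/CCC#C[Si](C)(C)C | intermediate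
15 | (3S)-5-{(2S,3S)-2-methyl-3-[4-(trimethylsilyl)but-3-yn-1-yl]oxiran-2-yl}pent-1-en-3-ol | C=C[C@@H](O)CC[C@]1(C)O[C@H]1CCC#C[Si](C)(C)C | intermediate
16 | (1S)-1-[(2R,5S)-5-ethenyl-2-methyloxolan-2-yl]-5-(trimethylsilyl)pent-4-yn-1-ol | C=C[C@@H]1CC[C@@](C)(O1)[C@@H](O)CCC#C[Si](C)(C)C | intermediate
17 | tert-butyl({(1S)-1-[(2R,5S)-5-ethenyl-2-methyloxolan-2-yl]-5-(trimethylsilyl)pent-4-yn-1-yl}oxy)dimethylsilane | C=C[C@@H]1CC[C@@](C)(O1)[C@@H](O[Si](C)(C)C(C)(C)C)CCC#C[Si](C)(C)C | intermediate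
18 | 1-{(2S,5R)-5-[(1S)-1-{[tert-butyl(dimethyl)silyl]oxy}-5-(trimethylsilyl)pent-4-yn-1-yl]-5-methyloxolan-2-yl}ethan-1-one | CC(=O)[C@@H]1CC[C@@](C)(O1)[C@@H](O[Si](C)(C)C(C)(C)C)CCC#C[Si](C)(C)C | intermediate
19 | prop-2-yn-1-ol (propargyl alcohol) | OCC#C | starting material
20 | 4-(propan-2-yl)-2,5-dihydro-1,2-oxamagnesole (cyclic alkenylmagnesium alkoxide, Mg cis to CH2O) | CC(C)C1=C[Mg]OC1 | intermediate
21 | (2Z)-3-iodo-2-(propan-2-yl)prop-2-en-1-ol (I cis to CH2OH) | OC/C(=C\I)C(C)C | intermediate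
22 | (1Z)-2-(bromomethyl)-1-iodo-3-methylbut-1-ene | BrC/C(=C\I)C(C)C | intermediate
23 | (1Z)-1-iodo-2-(iodomethyl)-3-methylbut-1-ene | IC/C(=C\I)C(C)C | intermediate
24 | lithium 1-{(2S,5R)-5-[(1S)-1-{[tert-butyl(dimethyl)silyl]oxy}-5-(trimethylsilyl)pent-4-yn-1-yl]-5-methyloxolan-2-yl}ethen-1-olate | [Li]OC(=C)[C@@H]1CC[C@@](C)(O1)[C@@H](O[Si](C)(C)C(C)(C)C)CCC#C[Si](C)(C)C | intermediate
25 | (4E)-1-{(2S,5R)-5-[(1S)-1-{[tert-butyl(dimethyl)silyl]oxy}-5-(trimethylsilyl)pent-4-yn-1-yl]-5-methyloxolan-2-yl}-4-(iodomethylidene)-5-methylhexan-1-one (I cis to the CH2CH2 chain) | I/C=C(\CCC(=O)[C@@H]1CC[C@@](C)(O1)[C@@H](O[Si](C)(C)C(C)(C)C)CCC#C[Si](C)(C)C)C(C)C | intermediate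
26 | (2R,5E)-2-{(2S,5R)-5-[(1S)-1-{[tert-butyl(dimethyl)silyl]oxy}-5-(trimethylsilyl)pent-4-yn-1-yl]-5-methyloxolan-2-yl}-5-(iodomethylidene)-6-methylheptan-2-ol | I/C=C(\CC[C@@](C)(O)[C@@H]1CC[C@@](C)(O1)[C@@H](O[Si](C)(C)C(C)(C)C)CCC#C[Si](C)(C)C)C(C)C | intermediate
27 | (1S)-1-{(2R,5S)-5-[(2R,5E)-2-hydroxy-5-(iodomethylidene)-6-methylheptan-2-yl]-2-methyloxolan-2-yl}pent-4-yn-1-ol | I/C=C(\CC[C@@](C)(O)[C@@H]1CC[C@@](C)(O1)[C@@H](O)CCC#C)C(C)C | intermediate
28 | alkenylalane from 27: C≡CH turned into (E)-C(CH3)=CH–AlMe2, both OH as O–AlMe2 | I/C=C(\CC[C@@](C)(O[Al](C)C)[C@@H]1CC[C@@](C)(O1)[C@@H](O[Al](C)C)CC/C(C)=C/[Al](C)C)C(C)C | intermediate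
29 | (1R,2S,5E,7E,11R,12S)-1,5,11-trimethyl-8-(propan-2-yl)-15-oxabicyclo[10.2.1]pentadeca-5,7-diene-2,11-diol | O[C@H]1CC/C(C)=C/C=C(/C(C)C)CC[C@@](C)(O)[C@@H]2CC[C@@]1(C)O2 | intermediate
30 | (1R,2S,5E,7E,11R,12S)-11-hydroxy-1,5,11-trimethyl-8-(propan-2-yl)-15-oxabicyclo[10.2.1]pentadeca-5,7-dien-2-yl acetate | CC(=O)O[C@H]1CC/C(C)=C/C=C(/C(C)C)CC[C@@](C)(O)[C@@H]2CC[C@@]1(C)O2 | target

**Step count and risks**

Total step count: 18. Longest linear sequence: 12 steps (1–3, 7–10, 14–18; the path 4–6, 7–10, 14–18 is equally long).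

The three steps most likely to fail:

Step 10 (Wacker oxidation next to an ether oxygen with a silylalkyne present). The aldehyde regioisomer may form, or the cationic palladium/silver pair may attack the alkyne. The fallback sets out from 17 and comes back at 18. The vinyl group is cleaved (OsO4 cat., NaIO4, 2,6-lutidine, dioxane/H2O) to (2S,5R)-5-[(1S)-1-{[tert-butyl(dimethyl)silyl]oxy}-5-(trimethylsilyl)pent-4-yn-1-yl]-5-methyloxolane-2-carbaldehyde F1. MeMgBr (Et2O, −78 °C) then gives 1-{(2S,5R)-5-[(1S)-1-{[tert-butyl(dimethyl)silyl]oxy}-5-(trimethylsilyl)pent-4-yn-1-yl]-5-methyloxolan-2-yl}ethan-1-ol F2 as a mixture of carbinol epimers, and Dess–Martin periodinane (CH2Cl2) oxidises it to 18. This replaces the alkene oxidation by C=C cleavage and C–C re-formation, so no regioisomer can arise.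

Step 14 (mono-alkylation of a methyl ketone enolate). Proton transfer between enolate and product can cause dialkylation and epimerisation at C11. The fallback sets out from 18 and comes back at 25. Condensation with Me2NNH2 (AcOH cat., EtOH) gives the N,N-dimethylhydrazone of 18 F3. Its aza-enolate (LiN(i-Pr)2, THF, −78 → 0 °C) is alkylated with 23 at −78 °C, only at the methyl-derived carbon, to the N,N-dimethylhydrazone of 25 F4. Aqueous Cu(OAc)2 in THF hydrolyses the hydrazone to 25.

Step 17 (the proposed one-pot carboalumination and macrocyclising coupling). The risks are methyl transfer from Al–Me to the alkenyl iodide, protodemetalation of the alane at high dilution, and oligomerisation. The fallback uses known chemistry, sets out from 27 and comes back at 29. The same Zr-catalysed carboalumination is quenched with 2-isopropoxy-4,4,5,5-tetramethyl-1,3,2-dioxaborolane (Al-to-B transfer) to give, after aqueous work-up, the isolable (1S,4E)-1-{(2R,5S)-5-[(2R,5E)-2-hydroxy-5-(iodomethylidene)-6-methylheptan-2-yl]-2-methyloxolan-2-yl}-4-methyl-5-(4,4,5,5-tetramethyl-1,3,2-dioxaborolan-2-yl)pent-4-en-1-ol F5. A Suzuki–Miyaura macrocyclisation (PdCl2(dppf) 20 mol %, AsPh3, Cs2CO3, DMF/THF/H2O, 23 °C, 1 mM) then closes the ring to 29.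

Further compounds
F1 | step 10 | (2S,5R)-5-[(1S)-1-{[tert-butyl(dimethyl)silyl]oxy}-5-(trimethylsilyl)pent-4-yn-1-yl]-5-methyloxolane-2-carbaldehyde | O=C[C@@H]1CC[C@@](C)(O1)[C@@H](O[Si](C)(C)C(C)(C)C)CCC#C[Si](C)(C)C
F2 | step 10 | 1-{(2S,5R)-5-[(1S)-1-{[tert-butyl(dimethyl)silyl]oxy}-5-(trimethylsilyl)pent-4-yn-1-yl]-5-methyloxolan-2-yl}ethan-1-ol (both carbinol epimers) | CC(O)[C@@H]1CC[C@@](C)(O1)[C@@H](O[Si](C)(C)C(C)(C)C)CCC#C[Si](C)(C)C
F3 | step 14 | N,N-dimethylhydrazone of 18 | CC(=NN(C)C)[C@@H]1CC[C@@](C)(O1)[C@@H](O[Si](C)(C)C(C)(C)C)CCC#C[Si](C)(C)C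
F4 | step 14 | N,N-dimethylhydrazone of 25 | I/C=C(\CCC(=NN(C)C)[C@@H]1CC[C@@](C)(O1)[C@@H](O[Si](C)(C)C(C)(C)C)CCC#C[Si](C)(C)C)C(C)C
F5 | step 17 | (1S,4E)-1-{(2R,5S)-5-[(2R,5E)-2-hydroxy-5-(iodomethylidene)-6-methylheptan-2-yl]-2-methyloxolan-2-yl}-4-methyl-5-(4,4,5,5-tetramethyl-1,3,2-dioxaborolan-2-yl)pent-4-en-1-ol | I/C=C(\CC[C@@](C)(O)[C@@H]1CC[C@@](C)(O1)[C@@H](O)CC/C(C)=C/B2OC(C)(C)C(C)(C)O2)C(C)C
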